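**Plan**
1. Numbering used below (iridal type): ring A = C11(spiro)–C6–C7–C8–C9–C10; ring B = C11–C12–C13–C14–C26; C3–C5 = hydroxypropyl on C6; C2(CH3)–C1HO on C7; side chain C15(C27H2OAc)=C16–C17=C18–C19(=CH2)–C20…C23 on C14.
2. Cuts: C14–C15 (ketone α-alkenylation with bromotrienol 26); C7=C2 (isopropenyl addition, then oxidative 1,3-transposition); C10–CH3; then, in one event, the ring B bond C12–C13 together with the C11–C6 bond (Nazarov cyclisation/semipinacol ring expansion), back to cyclopentanone 6 and an acrolein α-anion equivalent.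
3. Forward: cyclopentanone 6 (future C6–C10) → dienone 12 → step 6 closes ring B and turns the five-membered carbinol ring into ring A with spiro C11 → C10 methylation, C7 ketone, isopropenyl carbinol → side chain on C14 → acetate, enal, C26–OH, desilylation.
4. Enabling feature: the C26 carbinol carbon flanked by C14 and the quaternary C11 is a cyclopentanone (Nazarov) retron whose bond opposite the carbonyl is C12–C13, both CH2; the tertiary oxygen on C10, next to C11, can push a 1,2-shift that makes C11 quaternary and returns C10 as a ketone for the methyl addition.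
5. Stereochemistry: Rh/BINAP conjugate silylation (temporary C7 centre) → C6 trans by equilibration → C10 carbinol by addition anti to the C6 chain → C11 by stereospecific shift of C6 under chelate control; C10–CH3 by axial attack; C26 by C10–OH-directed hydride; C14 by epimer funnelling in that reduction; C15=C16 and C17=C18 from stannane and bromide couplings with retention; C7=C2 from the chair-like [3,3] shift.

Key step: step 6

Remark: compounds 1, 2, 7, 19, 21 and 23 are taken as commercial; the sense of induction in step 2 is assumed to follow that of rhodium/BINAP additions to cyclopent-2-enone (the other BINAP enantiomer would be used if it proves opposite).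

**Step 1**
Reactants: 1 2-iodocyclopent-2-en-1-one; 2 tert-butyl(diphenyl)(prop-2-en-1-yloxy)silane
Product: 4 2-{3-[(tert-butyldiphenylsilyl)oxy]propyl}cyclopent-2-en-1-one, via B-alkylborane 3 (not isolated)
Conditions: 2, 9-BBN-H, THF, 0 → 23 °C; then 1, PdCl2(dppf), AsPh3, Cs2CO3, DMF/THF/H2O, 23 °C
Reagents that add atoms: none
Why: Anti-Markovnikov hydroboration gives a primary alkylborane that undergoes B-alkyl Suzuki–Miyaura coupling with the α-iodoenone, no stereocentre being formed.

**Step 2**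
Reactants: 4
Product: 6 (2S,3S)-2-{3-[(tert-butyldiphenylsilyl)oxy]propyl}-3-[dimethyl(phenyl)silyl]cyclopentan-1-one, via cis epimer 5 (not isolated)
Conditions: PhMe2Si–B(pin) (1.5 equiv), [Rh(cod)2]OTf (5 mol %), (S)-BINAP (6 mol %), Et3N, 1,4-dioxane/H2O (10:1), 50 °C; then DBU, CH2Cl2, 23 °C
Reagents that add atoms: 2-[dimethyl(phenyl)silyl]-4,4,5,5-tetramethyl-1,3,2-dioxaborolane, CC1(C)OB(OC1(C)C)[Si](C)(C)c1ccccc1
Why: Rhodium-catalysed enantioselective conjugate silyl transfer from the Si–B reagent sets the silyl-bearing centre (future C7) under ligand control, and base equilibration of the α-centre (future C6) should give the favoured 2,3-trans ketone.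

**Step 3**
Reactants: 6; 7 2-bromo-3,3-diethoxyprop-1-ene
Product: 10 2-[(1S,2S,3S)-2-{3-[(tert-butyldiphenylsilyl)oxy]propyl}-3-[dimethyl(phenyl)silyl]-1-hydroxycyclopentyl]prop-2-enal, via vinyllithium 8 (not isolated), via diethyl acetal adduct 9 (not isolated)
Conditions: 7, t-BuLi (2 equiv), THF, −78 °C; CeCl3; 6, −78 °C; then 1 M aq. oxalic acid, THF, 0 → 23 °C
Reagents that add atoms: water, O
Why: Lithium–bromine exchange gives an acrolein α-anion equivalent whose organocerium form adds to the hindered ketone without enolisation and anti to the adjacent propyl chain (as nucleophiles do on 2,3-trans-disubstituted cyclopentanones), which sets the future C10 carbinol with OH cis to the chain, and mild acid unmasks the enal.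

**Step 4**
Reactants: 10
Product: 11 2-[(1S,2S,3S)-2-{3-[(tert-butyldiphenylsilyl)oxy]propyl}-3-[dimethyl(phenyl)silyl]-1-hydroxycyclopentyl]penta-1,4-dien-3-ol (both C3 epimers)
Conditions: CH2=CHMgBr (2.5 equiv), THF, −78 °C
Reagents that add atoms: vinylmagnesium bromide, C=C[Mg]Br
Why: 1,2-Grignard addition to the α-substituted acrolein; the new carbinol centre is removed in step 5.

**Step 5**
Reactants: 11
Product: 12 2-[(1S,2S,3S)-2-{3-[(tert-butyldiphenylsilyl)oxy]propyl}-3-[dimethyl(phenyl)silyl]-1-hydroxycyclopentyl]penta-1,4-dien-3-one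
Conditions: Dess–Martin periodinane, NaHCO3, CH2Cl2, 0 °C; used without storage
Reagents that add atoms: none
Why: Dess–Martin oxidation of the secondary bis-allylic alcohol gives the cross-conjugated dienone and leaves the tertiary alcohol untouched.

**Step 6**
Reactants: 12
Product: 14 (5S,9S,10S)-10-{3-[(tert-butyldiphenylsilyl)oxy]propyl}-9-[dimethyl(phenyl)silyl]spiro[4.5]decane-1,6-dione, via oxyallyl cation 13 (not isolated)
Conditions: Sc(OTf)3 (1.0 equiv), ClCH2CH2Cl, 0 → 40 °C
Reagents that add atoms: none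
Why: Proposed new method: trivalent scandium should bind the ketone oxygen and the neighbouring tertiary hydroxyl of 12 as a six-membered chelate; the pentadienyl cation then closes by thermal conrotatory 4π electrocyclisation (Nazarov cyclisation, the closure of ring B) between the unsubstituted termini C12 and C13 to give oxyallyl cation 13, and the C10 carbinol next to the cationic C11 discharges it by a semipinacol 1,2-shift of C6, which expands the carbinol ring to the cyclohexanone ring A and makes C11 the spiro carbon. The closest known reaction type is the acid-catalysed tandem Nazarov cyclisation/semipinacol rearrangement of α-(1-hydroxycyclobutyl) divinyl ketones to spiro[4.4]nonane-1,6-diones; the extension here is an unstrained cyclopentanol donor and CH2 termini, which should still be downhill because a delocalised cation is exchanged for two carbonyl groups. No stereocentre arises in the electrocyclisation (C12 and C13 are CH2), so torquoselectivity is irrelevant. C11 is set in the shift: the chelate holds O10 syn to O26, C6 and C9 then flank the empty orbital on opposite faces, and C6 migrates suprafacially with retention to the face fixed by the C10 configuration, which places C26 cis to the C6 chain on ring A. The step needs the shift to beat loss of a β-proton (ordinary Nazarov termination) and C6 to migrate instead of C9: the non-basic triflate medium slows elimination, and C6 is the more substituted carbon and is further stabilised in the bridged transition state by the β-silyl group on C7.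

**Step 7**
Reactants: 14
Product: 15 (5R,6S,9S,10S)-10-{3-[(tert-butyldiphenylsilyl)oxy]propyl}-9-[dimethyl(phenyl)silyl]-6-hydroxy-6-methylspiro[4.5]decan-1-one
Conditions: MeMgBr (1.2 equiv), CeCl3, THF, −78 °C; AcOH quench at −78 °C
Reagents that add atoms: methylmagnesium bromide, C[Mg]Br
Why: Organocerium 1,2-addition should select the cyclohexanone carbonyl (C10) over the less electrophilic cyclopentanone (C26), and axial attack anti to the axial C11–C26 bond (Felkin–Anh) in the chair with the C6 chain equatorial should place methyl cis to C12 and hydroxyl cis to C26.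

**Step 8**
Reactants: 15
Product: 16 (5R,6S,9S,10S)-10-{3-[(tert-butyldiphenylsilyl)oxy]propyl}-6,9-dihydroxy-6-methylspiro[4.5]decan-1-one
Conditions: Hg(OAc)2 (1.5 equiv), AcOOH, AcOH, 23 °C
Reagents that add atoms: peracetic acid, CC(=O)OO
Why: Fleming–Tamao oxidation (ipso-mercuration of the phenylsilane, then peracid oxidation of the C–Si bond) converts C7–Si into C7–OH with retention.

**Step 9**
Reactants: 16
Product: 17 (5R,6S,10S)-6-{3-[(tert-butyldiphenylsilyl)oxy]propyl}-10-hydroxy-10-methylspiro[4.5]decane-1,7-dione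
Conditions: Dess–Martin periodinane, NaHCO3, CH2Cl2, 23 °C
Reagents that add atoms: none
Why: Buffered Dess–Martin oxidation of the secondary alcohol gives the C7 ketone under conditions that should not epimerise C6.

**Step 10**
Reactants: 17
Product: 18 (5R,6S,9R,10S)-10-{3-[(tert-butyldiphenylsilyl)oxy]propyl}-6,9-dihydroxy-6-methyl-9-(prop-1-en-2-yl)spiro[4.5]decan-1-one
Conditions: CH2=C(CH3)MgBr (3 equiv), CeCl3, THF, −78 °C; AcOH quench at −78 °C
Reagents that add atoms: isopropenylmagnesium bromide, CC(=C)[Mg]Br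
Why: Organocerium addition should take the more accessible cyclohexanone (C7) in preference to the neopentyl cyclopentanone (C26), by equatorial attack because the axial face is blocked by the axial C26 on C11; the new carbinol centre is removed in step 18.

**Step 11**
Reactants: 19 6-methylhept-5-en-2-one
Product: 20 6-methylhepta-1,5-dien-2-yl trifluoromethanesulfonate
Conditions: LiN(i-Pr)2, THF, −78 °C; PhNTf2, −78 → 0 °C
Reagents that add atoms: N-phenylbis(trifluoromethanesulfonimide), O=S(=O)(N(c1ccccc1)S(=O)(=O)C(F)(F)F)C(F)(F)F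
Why: Kinetic deprotonation at the methyl group and O-triflation give the terminal enol triflate (future C19=CH2).

**Step 12**
Reactants: 20; 21 (E)-1,2-bis(tributylstannyl)ethene
Product: 22 tributyl[(1E)-7-methyl-3-methylideneocta-1,6-dien-1-yl]stannane
Conditions: 21 (3 equiv), Pd(PPh3)4 (5 mol %), LiCl, THF, 65 °C
Reagents that add atoms: none
Why: Stille coupling of the vinyl triflate with one tin terminus of the excess distannane keeps the E geometry that becomes C17=C18.

**Step 13**
Reactants: 23 methyl prop-2-ynoate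
Product: 24 methyl (2E)-2,3-dibromoprop-2-enoate
Conditions: Br2, CH2Cl2, 0 → 23 °C
Reagents that add atoms: bromine, BrBr
Why: Anti addition of bromine to the alkyne gives the E dibromide.

**Step 14**
Reactants: 22; 24
Product: 25 methyl (2E,4E)-2-bromo-10-methyl-6-methylideneundeca-2,4,9-trienoate
Conditions: Pd2(dba)3 (2.5 mol %), AsPh3 (20 mol %), NMP, 23 °C
Reagents that add atoms: none
Why: Oxidative addition takes place at the more electrophilic β C–Br bond of the 2,3-dibromoacrylate, and Stille coupling with retention at both partners places the ester carbon (future C27) cis to the dienyl group (future C17).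

**Step 15**
Reactants: 25
Product: 26 (2E,4E)-2-bromo-10-methyl-6-methylideneundeca-2,4,9-trien-1-ol
Conditions: i-Bu2AlH (2.2 equiv), CH2Cl2, −78 °C; aq. potassium sodium tartrate work-up
Reagents that add atoms: none
Why: 1,2-Reduction of the conjugated ester gives the allylic alcohol without touching the vinyl bromide.

**Step 16**
Reactants: 18; 26
Product: 27 (2S,5R,6S,9R,10S)-10-{3-[(tert-butyldiphenylsilyl)oxy]propyl}-6,9-dihydroxy-2-[(2Z,4E)-1-hydroxy-10-methyl-6-methylideneundeca-2,4,9-trien-2-yl]-6-methyl-9-(prop-1-en-2-yl)spiro[4.5]decan-1-one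
Conditions: 18, LiN(SiMe3)2 (4.5 equiv in all), THF, −78 → 0 °C; 26, Pd2(dba)3 (2.5 mol %), P(t-Bu)3·HBF4 (10 mol %), toluene, 23 → 45 °C; AcOH, −78 °C
Reagents that add atoms: none
Why: Palladium-catalysed α-alkenylation of a ketone enolate with an alkenyl bromide: C14 is the only enolisable position of the C26 ketone (C11 is quaternary), complete enolisation also blocks retro-aldol opening at C10–C11, the bromoalkene geometry is retained, and the new C14 centre stays epimerisable until it is fixed in step 19.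

**Step 17**
Reactants: 27
Product: 28 [(2Z,4E)-2-[(2S,5R,6S,9R,10S)-10-{3-[(tert-butyldiphenylsilyl)oxy]propyl}-6,9-dihydroxy-6-methyl-1-oxo-9-(prop-1-en-2-yl)spiro[4.5]decan-2-yl]-10-methyl-6-methylideneundeca-2,4,9-trien-1-yl] acetate
Conditions: Ac2O (1.1 equiv), pyridine, DMAP (5 mol %), CH2Cl2, 0 °C
Reagents that add atoms: acetic anhydride, CC(=O)OC(C)=O
Why: The primary allylic hydroxyl is acetylated selectively in the presence of two hindered tertiary alcohols.

**Step 18**
Reactants: 28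
Product: 29 [(2Z,4E)-2-[(2S,5R,6S,9E,10R)-10-{3-[(tert-butyldiphenylsilyl)oxy]propyl}-6-hydroxy-6-methyl-1-oxo-9-(1-oxopropan-2-ylidene)spiro[4.5]decan-2-yl]-10-methyl-6-methylideneundeca-2,4,9-trien-1-yl] acetate
Conditions: pyridinium chlorochromate (PyH)[CrO3Cl] (3 equiv), NaOAc, 4 Å MS, CH2Cl2, 23 °C
Reagents that add atoms: pyridinium chlorochromate, [O-][Cr](=O)(=O)Cl.c1cc[nH+]cc1
Why: Babler–Dauben oxidative transposition ([3,3] shift of the tertiary allylic chromate, then oxidation at C1) gives the tetrasubstituted enal, and a chair-like transition state on the axial C7 oxygen that keeps the bulkier ring branch C6 away from the chromium-bearing terminus should place CHO cis to C8; this geometric preference is an expectation, not a certainty.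

**Step 19**
Reactants: 29
Product: 30 [(2Z,4E)-2-[(1R,2S,5S,6S,9E,10R)-10-{3-[(tert-butyldiphenylsilyl)oxy]propyl}-1,6-dihydroxy-6-methyl-9-(1-oxopropan-2-ylidene)spiro[4.5]decan-2-yl]-10-methyl-6-methylideneundeca-2,4,9-trien-1-yl] acetate
Conditions: Me4NBH(OAc)3 (5 equiv), MeCN/AcOH (1:1), −30 °C
Reagents that add atoms: none
Why: Hydroxyl-directed (Evans–Saksena) reduction delivers hydride from the C10–O face to give the C26 alcohol with OH on the C6 side; the readily enolised α-alkenyl ketone should funnel through the 14S epimer, whose side chain lies away from the incoming hydride (OH cis to the side chain), while the hindered tetrasubstituted enal and the acetate should not be reduced at this temperature.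

**Step 20**
Reactants: 30
Product: 31 [(2Z,4E)-2-[(1R,2S,5S,6S,9E,10R)-1,6-dihydroxy-10-(3-hydroxypropyl)-6-methyl-9-(1-oxopropan-2-ylidene)spiro[4.5]decan-2-yl]-10-methyl-6-methylideneundeca-2,4,9-trien-1-yl] acetate (target)
Conditions: HF·pyridine, pyridine, THF, 0 → 23 °C
Reagents that add atoms: none
Why: Buffered fluoride cleaves the primary silyl ether without affecting the acetate, the enal or the polyene.

**Compound list**
1 | 2-iodocyclopent-2-en-1-one | O=C1CCC=C1I | starting material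
2 | tert-butyl(diphenyl)(prop-2-en-1-yloxy)silane | C=CCO[Si](c1ccccc1)(c1ccccc1)C(C)(C)C | starting material
3 | 9-{3-[(tert-butyldiphenylsilyl)oxy]propyl}-9-borabicyclo[3.3.1]nonane | CC(C)(C)[Si](OCCCB1C2CCCC1CCC2)(c1ccccc1)c1ccccc1 | intermediate
4 | 2-{3-[(tert-butyldiphenylsilyl)oxy]propyl}cyclopent-2-en-1-one | O=C1CCC=C1CCCO[Si](c1ccccc1)(c1ccccc1)C(C)(C)C | intermediate
5 | (2R,3S)-2-{3-[(tert-butyldiphenylsilyl)oxy]propyl}-3-[dimethyl(phenyl)silyl]cyclopentan-1-one (cis) | O=C1[C@@H](CCCO[Si](c2ccccc2)(c2ccccc2)C(C)(C)C)[C@@H]([Si](C)(C)c2ccccc2)CC1 | intermediate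
6 | (2S,3S)-2-{3-[(tert-butyldiphenylsilyl)oxy]propyl}-3-[dimethyl(phenyl)silyl]cyclopentan-1-one (trans) | O=C1[C@H](CCCO[Si](c2ccccc2)(c2ccccc2)C(C)(C)C)[C@@H]([Si](C)(C)c2ccccc2)CC1 | intermediate
7 | 2-bromo-3,3-diethoxyprop-1-ene | C=C(Br)C(OCC)OCC | starting material
8 | (3,3-diethoxyprop-1-en-2-yl)lithium | [Li]C(=C)C(OCC)OCC | intermediate
9 | (1S,2S,3S)-2-{3-[(tert-butyldiphenylsilyl)oxy]propyl}-1-(3,3-diethoxyprop-1-en-2-yl)-3-[dimethyl(phenyl)silyl]cyclopentan-1-ol | C=C(C(OCC)OCC)[C@@]1(O)[C@H](CCCO[Si](c2ccccc2)(c2ccccc2)C(C)(C)C)[C@@H]([Si](C)(C)c2ccccc2)CC1 | intermediate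
10 | 2-[(1S,2S,3S)-2-{3-[(tert-butyldiphenylsilyl)oxy]propyl}-3-[dimethyl(phenyl)silyl]-1-hydroxycyclopentyl]prop-2-enal | C=C(C=O)[C@@]1(O)[C@H](CCCO[Si](c2ccccc2)(c2ccccc2)C(C)(C)C)[C@@H]([Si](C)(C)c2ccccc2)CC1 | intermediate
11 | 2-[(1S,2S,3S)-2-{3-[(tert-butyldiphenylsilyl)oxy]propyl}-3-[dimethyl(phenyl)silyl]-1-hydroxycyclopentyl]penta-1,4-dien-3-ol (C3 epimers) | C=CC(O)C(=C)[C@@]1(O)[C@H](CCCO[Si](c2ccccc2)(c2ccccc2)C(C)(C)C)[C@@H]([Si](C)(C)c2ccccc2)CC1 | intermediate
12 | 2-[(1S,2S,3S)-2-{3-[(tert-butyldiphenylsilyl)oxy]propyl}-3-[dimethyl(phenyl)silyl]-1-hydroxycyclopentyl]penta-1,4-dien-3-one | C=CC(=O)C(=C)[C@@]1(O)[C@H](CCCO[Si](c2ccccc2)(c2ccccc2)C(C)(C)C)[C@@H]([Si](C)(C)c2ccccc2)CC1 | intermediate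
13 | 3-[(1S,2S,3S)-2-{3-[(tert-butyldiphenylsilyl)oxy]propyl}-3-[dimethyl(phenyl)silyl]-1-hydroxycyclopentyl]-2-hydroxycyclopent-2-en-1-ylium (oxyallyl cation of ring B, scandium-bound) | OC1=C(CC[CH+]1)[C@@]1(O)[C@H](CCCO[Si](c2ccccc2)(c2ccccc2)C(C)(C)C)[C@@H]([Si](C)(C)c2ccccc2)CC1 | intermediate
14 | (5S,9S,10S)-10-{3-[(tert-butyldiphenylsilyl)oxy]propyl}-9-[dimethyl(phenyl)silyl]spiro[4.5]decane-1,6-dione | C1CC[C@]2([C@H](CCCO[Si](c3ccccc3)(c3ccccc3)C(C)(C)C)[C@@H]([Si](C)(C)c3ccccc3)CCC2=O)C1=O | intermediate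
15 | (5R,6S,9S,10S)-10-{3-[(tert-butyldiphenylsilyl)oxy]propyl}-9-[dimethyl(phenyl)silyl]-6-hydroxy-6-methylspiro[4.5]decan-1-one | C1CC[C@]2([C@H](CCCO[Si](c3ccccc3)(c3ccccc3)C(C)(C)C)[C@@H]([Si](C)(C)c3ccccc3)CC[C@]2(C)O)C1=O | intermediate
16 | (5R,6S,9S,10S)-10-{3-[(tert-butyldiphenylsilyl)oxy]propyl}-6,9-dihydroxy-6-methylspiro[4.5]decan-1-one | C1CC[C@]2([C@H](CCCO[Si](c3ccccc3)(c3ccccc3)C(C)(C)C)[C@@H](O)CC[C@]2(C)O)C1=O | intermediate
17 | (5R,6S,10S)-6-{3-[(tert-butyldiphenylsilyl)oxy]propyl}-10-hydroxy-10-methylspiro[4.5]decane-1,7-dione | C1CC[C@]2([C@H](CCCO[Si](c3ccccc3)(c3ccccc3)C(C)(C)C)C(=O)CC[C@]2(C)O)C1=O | intermediate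
18 | (5R,6S,9R,10S)-10-{3-[(tert-butyldiphenylsilyl)oxy]propyl}-6,9-dihydroxy-6-methyl-9-(prop-1-en-2-yl)spiro[4.5]decan-1-one | C1CC[C@]2([C@H](CCCO[Si](c3ccccc3)(c3ccccc3)C(C)(C)C)[C@@](O)(C(C)=C)CC[C@]2(C)O)C1=O | intermediate
19 | 6-methylhept-5-en-2-one | CC(=O)CCC=C(C)C | starting material
20 | 6-methylhepta-1,5-dien-2-yl trifluoromethanesulfonate | C=C(OS(=O)(=O)C(F)(F)F)CCC=C(C)C | intermediate
21 | (E)-1,2-bis(tributylstannyl)ethene | CCCC[Sn](CCCC)(CCCC)/C=C/[Sn](CCCC)(CCCC)CCCC | starting material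
22 | tributyl[(1E)-7-methyl-3-methylideneocta-1,6-dien-1-yl]stannane | C=C(/C=C/[Sn](CCCC)(CCCC)CCCC)CCC=C(C)C | intermediate
23 | methyl prop-2-ynoate | C#CC(=O)OC | starting material
24 | methyl (2E)-2,3-dibromoprop-2-enoate | COC(=O)/C(Br)=C\Br | intermediate
25 | methyl (2E,4E)-2-bromo-10-methyl-6-methylideneundeca-2,4,9-trienoate | COC(=O)/C(Br)=C\C=C\C(=C)CCC=C(C)C | intermediate
26 | (2E,4E)-2-bromo-10-methyl-6-methylideneundeca-2,4,9-trien-1-ol | OC/C(Br)=C\C=C\C(=C)CCC=C(C)C | intermediate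
27 | (2S,5R,6S,9R,10S)-10-{3-[(tert-butyldiphenylsilyl)oxy]propyl}-6,9-dihydroxy-2-[(2Z,4E)-1-hydroxy-10-methyl-6-methylideneundeca-2,4,9-trien-2-yl]-6-methyl-9-(prop-1-en-2-yl)spiro[4.5]decan-1-one | C=C(/C=C/C=C(\CO)[C@@H]1CC[C@]2([C@H](CCCO[Si](c3ccccc3)(c3ccccc3)C(C)(C)C)[C@@](O)(C(C)=C)CC[C@]2(C)O)C1=O)CCC=C(C)C | intermediate
28 | [(2Z,4E)-2-[(2S,5R,6S,9R,10S)-10-{3-[(tert-butyldiphenylsilyl)oxy]propyl}-6,9-dihydroxy-6-methyl-1-oxo-9-(prop-1-en-2-yl)spiro[4.5]decan-2-yl]-10-methyl-6-methylideneundeca-2,4,9-trien-1-yl] acetate | C=C(/C=C/C=C(\COC(C)=O)[C@@H]1CC[C@]2([C@H](CCCO[Si](c3ccccc3)(c3ccccc3)C(C)(C)C)[C@@](O)(C(C)=C)CC[C@]2(C)O)C1=O)CCC=C(C)C | intermediate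
29 | [(2Z,4E)-2-[(2S,5R,6S,9E,10R)-10-{3-[(tert-butyldiphenylsilyl)oxy]propyl}-6-hydroxy-6-methyl-1-oxo-9-(1-oxopropan-2-ylidene)spiro[4.5]decan-2-yl]-10-methyl-6-methylideneundeca-2,4,9-trien-1-yl] acetate | C=C(/C=C/C=C(\COC(C)=O)[C@@H]1CC[C@]2([C@H](CCCO[Si](c3ccccc3)(c3ccccc3)C(C)(C)C)/C(=C(\C)C=O)CC[C@]2(C)O)C1=O)CCC=C(C)C | intermediate
30 | [(2Z,4E)-2-[(1R,2S,5S,6S,9E,10R)-10-{3-[(tert-butyldiphenylsilyl)oxy]propyl}-1,6-dihydroxy-6-methyl-9-(1-oxopropan-2-ylidene)spiro[4.5]decan-2-yl]-10-methyl-6-methylideneundeca-2,4,9-trien-1-yl] acetate | C=C(/C=C/C=C(\COC(C)=O)[C@@H]1CC[C@]2([C@H](CCCO[Si](c3ccccc3)(c3ccccc3)C(C)(C)C)/C(=C(\C)C=O)CC[C@]2(C)O)[C@@H]1O)CCC=C(C)C | intermediate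
31 | [(2Z,4E)-2-[(1R,2S,5S,6S,9E,10R)-1,6-dihydroxy-10-(3-hydroxypropyl)-6-methyl-9-(1-oxopropan-2-ylidene)spiro[4.5]decan-2-yl]-10-methyl-6-methylideneundeca-2,4,9-trien-1-yl] acetate | C=C(/C=C/C=C(\COC(C)=O)[C@@H]1CC[C@]2([C@H](CCCO)/C(=C(\C)C=O)CC[C@]2(C)O)[C@@H]1O)CCC=C(C)C | target

**Step count and risks**
Total steps: 20. Longest linear sequence: 15 steps (1 → 31 through steps 1–10 and 16–20).

Steps most likely to fail:

1. Step 6 (Proposed new method). The oxyallyl cation may simply lose a proton from C12 or C13 (ordinary cyclopentenone formation), the unstrained carbinol ring may shift too slowly or through C9, or the bis-methylene dienone may polymerise before it cyclises. Fallback with known chemistry, in which ring B is brought in intact instead of being closed: from 6, addition of cyclopent-1-en-1-yllithium F1 (from 1-bromocyclopentene and t-BuLi, with CeCl3) gives the tertiary allylic alcohol F2. Hydroxyl-directed epoxidation (VO(acac)2, t-BuOOH) gives the epoxy alcohol F3; the epoxide face shown is the one required, and peracid epoxidation would be tried if the directed reaction gave the other. Lewis-acid semipinacol rearrangement of this 2,3-epoxy alcohol (BF3·OEt2, CH2Cl2, −78 °C) moves C6 anti to the breaking C–O bond and gives the spiro hydroxy ketone F4. Dess–Martin oxidation of F4 returns to 14.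

2. Step 16. The polyanion of 18 may open by retro-aldol cleavage of the C10–C11 bond before enolisation is complete, oxidative addition into the hindered bromodiene may be slow, and the β,γ-unsaturated ketone may drift into conjugation. Fallback: from 18, dehydrogenation with IBX (DMSO, 65 °C) gives the enone F5 and iodination (I2, pyridine) the α-iodoenone F6. Bromide 26 is converted into the stannane F7 (t-BuLi, then Bu3SnCl). Stille coupling of F6 with F7 (Pd2(dba)3, AsPh3, CuI, NMP) gives the cross-conjugated dienone F8, and conjugate reduction with [(Ph3P)CuH]6 followed by protonation returns to 27.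

3. Step 19. The C14 epimers may not funnel completely (two diastereomeric alcohols), and the enal may suffer partial 1,2-reduction. Fallback that reduces before the enal exists and protects C26: from 28, the same directed reduction gives the diol F9; the C14 epimers are separated here and the minor one is returned to 28 by Dess–Martin oxidation. TESOTf/2,6-lutidine at −78 °C should silylate only the secondary C26 hydroxyl and give the C26 triethylsilyl ether F10. Pyridinium chlorochromate (PyH)[CrO3Cl] then effects the transposition without a competing secondary alcohol and gives the silyl-protected enal F11. HF·pyridine removes both silyl groups from it to give 31.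

**Further compounds**
F1 | step 6 | cyclopent-1-en-1-yllithium | [Li]C1=CCCC1
F2 | step 6 | (1S,2S,3S)-2-{3-[(tert-butyldiphenylsilyl)oxy]propyl}-1-(cyclopent-1-en-1-yl)-3-[dimethyl(phenyl)silyl]cyclopentan-1-ol | C1=C(CCC1)[C@@]1(O)[C@H](CCCO[Si](c2ccccc2)(c2ccccc2)C(C)(C)C)[C@@H]([Si](C)(C)c2ccccc2)CC1
F3 | step 6 | (1S,2S,3S)-2-{3-[(tert-butyldiphenylsilyl)oxy]propyl}-3-[dimethyl(phenyl)silyl]-1-(6-oxabicyclo[3.1.0]hexan-1-yl)cyclopentan-1-ol (epoxide face as drawn) | C1CC[C@]2(O[C@@H]12)[C@@]1(O)[C@H](CCCO[Si](c3ccccc3)(c3ccccc3)C(C)(C)C)[C@@H]([Si](C)(C)c3ccccc3)CC1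
F4 | step 6 | 10-{3-[(tert-butyldiphenylsilyl)oxy]propyl}-9-[dimethyl(phenyl)silyl]-1-hydroxyspiro[4.5]decan-6-one (C5, C9, C10 as in 14; hydroxyl on the C10 side) | C1CC[C@]2([C@H](CCCO[Si](c3ccccc3)(c3ccccc3)C(C)(C)C)[C@@H]([Si](C)(C)c3ccccc3)CCC2=O)[C@H]1O
F5 | step 16 | (5R,6S,9R,10S)-10-{3-[(tert-butyldiphenylsilyl)oxy]propyl}-6,9-dihydroxy-6-methyl-9-(prop-1-en-2-yl)spiro[4.5]dec-2-en-1-one | O=C1C=CC[C@]12[C@H](CCCO[Si](c3ccccc3)(c3ccccc3)C(C)(C)C)[C@@](O)(C(C)=C)CC[C@]2(C)O
F6 | step 16 | 2-iodo derivative of F5 | O=C1C(I)=CC[C@]12[C@H](CCCO[Si](c3ccccc3)(c3ccccc3)C(C)(C)C)[C@@](O)(C(C)=C)CC[C@]2(C)O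
F7 | step 16 | (2E,4E)-10-methyl-6-methylidene-2-(tributylstannyl)undeca-2,4,9-trien-1-ol | OC/C(=C\C=C\C(=C)CCC=C(C)C)[Sn](CCCC)(CCCC)CCCC
F8 | step 16 | 2-[(2Z,4E)-1-hydroxy-10-methyl-6-methylideneundeca-2,4,9-trien-2-yl] derivative of F5 | C=C(/C=C/C=C(\CO)C1=CC[C@]2([C@H](CCCO[Si](c3ccccc3)(c3ccccc3)C(C)(C)C)[C@@](O)(C(C)=C)CC[C@]2(C)O)C1=O)CCC=C(C)C
F9 | step 19 | C26 alcohol of 28 (1R,2S; side chain and hydroxyl cis) | C=C(/C=C/C=C(\COC(C)=O)[C@@H]1CC[C@]2([C@H](CCCO[Si](c3ccccc3)(c3ccccc3)C(C)(C)C)[C@@](O)(C(C)=C)CC[C@]2(C)O)[C@@H]1O)CCC=C(C)C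
F10 | step 19 | C26 triethylsilyl ether of F9 | C=C(/C=C/C=C(\COC(C)=O)[C@@H]1CC[C@]2([C@H](CCCO[Si](c3ccccc3)(c3ccccc3)C(C)(C)C)[C@@](O)(C(C)=C)CC[C@]2(C)O)[C@@H]1O[Si](CC)(CC)CC)CCC=C(C)C
F11 | step 19 | C26 triethylsilyl ether of 30 | C=C(/C=C/C=C(\COC(C)=O)[C@@H]1CC[C@]2([C@H](CCCO[Si](c3ccccc3)(c3ccccc3)C(C)(C)C)/C(=C(\C)C=O)CC[C@]2(C)O)[C@@H]1O[Si](CC)(CC)CC)CCC=C(C)C
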